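**Retrosynthetic overview**
- Feature: in the flavone half, the biaryl carbon C6 lies between the oxygenated C5 and C7 and para to C8a–O1. The benzo ring (C4a, C5–C8, C8a) is therefore a 2-arylphloroglucinol. It has the same six carbons and three oxygens as a 4-alkoxy-6-(arylmethyl)pyran-2-one, and the biaryl bond is the Ar–CH2 bond of an arylacetic acid.
- Last C–C disconnection: flavanone C2–C1', the only stereocentre. This leads back to the arylboronic acid of the flavone half and 5,7-bis(benzyloxy)chromone (rhodium, chiral diene).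
- Flavone pyran-4-one ring: carbonylative annulation of an o-iodophenol with 1-(benzyloxy)-4-ethynylbenzene. The phenol oxygen (future O1) is the one para to the aryl group, kept distinct as an allyl ether.
- Flavone benzo ring: alkoxide-induced isomerisation of the pyran-2-one, which is made from the arylacetyl chloride and the dienolate of 2,2,6-trimethyl-4H-1,3-dioxin-4-one.
- Ring order: pyran-2-one (sacrificial), then flavone benzo ring, then flavone pyran-4-one ring. The chromone of the other half is made separately and becomes the flavanone in the coupling. Six benzyl ethers are removed last.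

Key step: step 7

Remark 1: the biaryl axis (flavanone C3' to flavone C6) carries only three oxygen ortho substituents and is taken as freely rotating at room temperature, so C2 is the only stereo-element to control.
Remark 2: the (1S,4S) antipode of the diene ligand in step 16 is chosen by analogy with the facial preference of this ligand family for cyclic enones. The choice is to be confirmed on a simple arylboronic acid, and the other antipode is used if the sense is opposite.

Step 1
Reactants: 1 2-hydroxyphenylacetic acid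
Product: 2 (5-chloro-2-hydroxyphenyl)acetic acid
Conditions: SO2Cl2 (1.05 equiv), CH2Cl2/Et2O, 0 °C to rt; crystallisation
Reagents that add atoms: sulfuryl chloride, O=S(=O)(Cl)Cl
Why: Electrophilic aromatic chlorination in which the phenol directs to its free para position (C5), the more crowded ortho site being the minor channel that crystallisation removes.

Step 2
Reactants: 2 (5-chloro-2-hydroxyphenyl)acetic acid
Product: 4 [2-(benzyloxy)-5-chlorophenyl]acetic acid, via benzyl ester 3 (not isolated)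
Conditions: BnBr (2.3 equiv), K2CO3, DMF, 60 °C; then NaOH, THF/MeOH/H2O, 50 °C; aq. HCl
Reagents that add atoms: benzyl bromide, BrCc1ccccc1; sodium hydroxide, [Na+].[OH-]
Why: Williamson etherification with concurrent esterification, followed by saponification that cleaves only the benzyl ester and leaves the aryl benzyl ether intact.

Step 3
Reactants: 4 [2-(benzyloxy)-5-chlorophenyl]acetic acid
Product: 5 [2-(benzyloxy)-5-chlorophenyl]acetyl chloride
Conditions: (COCl)2, DMF (cat.), CH2Cl2, 0 °C to rt; evaporated and used crude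
Reagents that add atoms: oxalyl chloride, O=C(Cl)C(=O)Cl
Why: Standard acid chloride formation under chloroiminium (Vilsmeier-type) catalysis, mild enough for the benzyl ether.

Step 4
Reactants: 5 [2-(benzyloxy)-5-chlorophenyl]acetyl chloride; 6 2,2,6-trimethyl-4H-1,3-dioxin-4-one
Product: 8 6-{3-[2-(benzyloxy)-5-chlorophenyl]-2-oxopropyl}-2,2-dimethyl-4H-1,3-dioxin-4-one, via lithium dienolate 7 (not isolated)
Conditions: 6 (2.2 equiv), LiN(SiMe3)2 (2.2 equiv), THF, −78 °C; then 5 (1 equiv), −78 °C; AcOH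
Reagents that add atoms: none
Why: Vinylogous Claisen-type C-acylation, in which the dioxinone dienolate reacts with acyl chlorides at its exocyclic γ-carbon fast enough at −78 °C to outrun ketene formation from 5, the second equivalent of dienolate taking up the acidic proton of the product.

Step 5
Reactants: 8 6-{3-[2-(benzyloxy)-5-chlorophenyl]-2-oxopropyl}-2,2-dimethyl-4H-1,3-dioxin-4-one
Product: 10 6-{[2-(benzyloxy)-5-chlorophenyl]methyl}-4-hydroxy-2H-pyran-2-one, via acylketene 9 (not isolated)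
Conditions: toluene, 110 °C
Reagents that add atoms: none
Why: Retro-hetero-Diels–Alder loss of acetone gives the acylketene, whose 1,3-diketone enol oxygen adds to the ketene carbon, which is the standard thermolysis of 6-(2-oxoalkyl)dioxinones to 4-hydroxypyran-2-ones.

Step 6
Reactants: 10 6-{[2-(benzyloxy)-5-chlorophenyl]methyl}-4-hydroxy-2H-pyran-2-one
Product: 11 4-(allyloxy)-6-{[2-(benzyloxy)-5-chlorophenyl]methyl}-2H-pyran-2-one
Conditions: allyl alcohol, PPh3, DIAD, THF, 0 °C to rt
Reagents that add atoms: allyl alcohol, C=CCO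
Why: Mitsunobu reaction of the acidic 4-OH, which alkylates on oxygen and avoids the C3-allylation that allyl halide and base tend to give with 4-hydroxypyranones.

Step 7
Reactants: 11 4-(allyloxy)-6-{[2-(benzyloxy)-5-chlorophenyl]methyl}-2H-pyran-2-one
Product: 13 5-(allyloxy)-2-[2-(benzyloxy)-5-chlorophenyl]benzene-1,3-diol, via ring-opened allyl ester 12 (not isolated)
Conditions: NaH (4 equiv), allyl alcohol, 0 °C to rt; then 11, 85–95 °C, argon; cold 1 M HCl
Reagents that add atoms: none
Why: Allyloxide adds to the lactone carbonyl C2 and expels the C6 enolate oxygen to give the sodium dienolate of ester 12, in which the ester carbon and the keto chain remain cis on the enol-ether double bond (2E by the sequence rules, and able to re-equilibrate through the dienolate); proton exchange in allyl alcohol then gives the benzylic enolate, which attacks the ester carbonyl, loses allyloxide and tautomerises to the arene, held as its phenolate until the acid quench. The closest known reactions are the alkoxide-induced isomerisation of 4-alkoxy-6-alkylpyran-2-ones to 5-alkoxyresorcinols and the magnesium alkoxide Claisen recyclisation of 6-acetonyl-4-hydroxypyran-2-ones and 3,5,7-trioxo esters to acylphloroglucinols. The single ring closed is the carbocycle, by a 6-(enolendo)-exo-trig Claisen (Dieckmann-type) condensation that joins the aryl-bearing carbon (future flavone C6) to the former lactone carbon (future C5 or C7, equivalent by symmetry at this stage). No stereocentre is created. The step needs acylation at the benzylic carbon instead of return to the lactone through oxygen: relactonisation is reversible and only regenerates 11, the aryl group makes the benzylic position several pKa units more acidic than the methyl group of the parent series, and aromatisation with phenolate formation makes the carbocyclic channel irreversible. Matching the alkoxide to the enol-ether group makes exchange at C4 invisible, and a bath below about 100 °C keeps the [3,3] shift of the allyl enol ether slow.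

Step 8
Reactants: 13 5-(allyloxy)-2-[2-(benzyloxy)-5-chlorophenyl]benzene-1,3-diol
Product: 14 5-(allyloxy)-1,3-bis(benzyloxy)-2-[2-(benzyloxy)-5-chlorophenyl]benzene
Conditions: BnBr (2.5 equiv), K2CO3, DMF, 60 °C
Reagents that add atoms: benzyl bromide, BrCc1ccccc1
Why: Williamson etherification of the two equivalent phenols, carbonate in DMF favouring O- over C-alkylation of the electron-rich ring.

Step 9
Reactants: 14 5-(allyloxy)-1,3-bis(benzyloxy)-2-[2-(benzyloxy)-5-chlorophenyl]benzene
Product: 15 3,5-bis(benzyloxy)-4-[2-(benzyloxy)-5-chlorophenyl]phenol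
Conditions: Pd(PPh3)4 (5 mol %), morpholine, THF, rt
Reagents that add atoms: none
Why: Tsuji–Trost-type deallylation, in which zerovalent palladium ionises the aryl allyl ether and morpholine traps the π-allyl complex, while benzyl ethers and the aryl chloride are inert at room temperature.

Step 10
Reactants: 15 3,5-bis(benzyloxy)-4-[2-(benzyloxy)-5-chlorophenyl]phenol
Product: 16 3,5-bis(benzyloxy)-4-[2-(benzyloxy)-5-chlorophenyl]-2-iodophenol
Conditions: NIS (1.0 equiv), CH2Cl2, −20 to 0 °C
Reagents that add atoms: N-iodosuccinimide, O=C1CCC(=O)N1I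
Why: Electrophilic aromatic iodination of the most electron-rich ring, whose para position is blocked by the aryl group and whose two ortho positions are equivalent, so one equivalent of reagent at low temperature should stop at a single mono-iodide.

Step 11
Reactants: 16 3,5-bis(benzyloxy)-4-[2-(benzyloxy)-5-chlorophenyl]-2-iodophenol; 17 1-(benzyloxy)-4-ethynylbenzene
Product: 20 5,7-bis(benzyloxy)-6-[2-(benzyloxy)-5-chlorophenyl]-2-[4-(benzyloxy)phenyl]-4H-chromen-4-one, via ynone 18 (not isolated), via diethylamino enone 19 (not isolated)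
Conditions: 17 (1.5 equiv), PdCl2(dppf) (5 mol %), CO (10 bar), Et2NH, 100 °C
Reagents that add atoms: carbon monoxide, [C-]#[O+]
Why: Carbonylative Sonogashira coupling followed by amine-relayed ring closure (the known carbonylative annulation of o-iodophenols with terminal alkynes), in which diethylamine adds to the ynone so that the phenol closes by 6-endo addition–elimination to the flavone instead of the aurone, the electron-rich aryl chloride being inert to the dppf-ligated catalyst.

Step 12
Reactants: 20 5,7-bis(benzyloxy)-6-[2-(benzyloxy)-5-chlorophenyl]-2-[4-(benzyloxy)phenyl]-4H-chromen-4-one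
Product: 21 5,7-bis(benzyloxy)-6-[2-(benzyloxy)-5-(4,4,5,5-tetramethyl-1,3,2-dioxaborolan-2-yl)phenyl]-2-[4-(benzyloxy)phenyl]-4H-chromen-4-one
Conditions: B2pin2, Pd2(dba)3 (2 mol %), XPhos (8 mol %), KOAc, 1,4-dioxane, 100 °C
Reagents that add atoms: bis(pinacolato)diboron, CC1(C)OB(OC1(C)C)B1OC(C)(C)C(C)(C)O1
Why: Miyaura borylation, in which the bulky electron-rich biarylphosphine allows oxidative addition to the electron-rich aryl chloride and the acetate base leaves the flavone and benzyl ethers untouched.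

Step 13
Reactants: 21 the pinacol boronate of step 12
Product: 22 {4-(benzyloxy)-3-[5,7-bis(benzyloxy)-2-(4-(benzyloxy)phenyl)-4-oxo-4H-chromen-6-yl]phenyl}boronic acid
Conditions: NaIO4, THF/H2O, rt; then 1 M HCl
Reagents that add atoms: water, O
Why: Periodate glycol cleavage of the pinacol released in the hydrolysis equilibrium drives the ester to the free boronic acid needed for transmetallation to rhodium.

Step 14
Reactants: 23 2,4,6-trihydroxyacetophenone
Product: 24 1-[2,4-bis(benzyloxy)-6-hydroxyphenyl]ethan-1-one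
Conditions: BnBr (2.05 equiv), K2CO3, DMF, rt to 40 °C
Reagents that add atoms: benzyl bromide, BrCc1ccccc1
Why: Selective Williamson etherification, which stops at the dibenzyl ether because the last phenol is hydrogen-bonded to the ketone and is much less nucleophilic.

Step 15
Reactants: 24 1-[2,4-bis(benzyloxy)-6-hydroxyphenyl]ethan-1-one
Product: 26 5,7-bis(benzyloxy)-4H-chromen-4-one, via enaminone 25 (not isolated)
Conditions: Me2NCH(OMe)2, toluene, 100 °C; concentrate; then conc. HCl, CH2Cl2, 40 °C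
Reagents that add atoms: N,N-dimethylformamide dimethyl acetal, COC(OC)N(C)C
Why: Enaminone formation at the acetyl methyl group followed by acid-promoted addition–elimination of the phenol with loss of dimethylamine, the standard enaminone route to 2,3-unsubstituted chromones.

Step 16
Reactants: 22 the boronic acid of step 13; 26 5,7-bis(benzyloxy)-4H-chromen-4-one
Product: 27 (2S)-5,7-bis(benzyloxy)-2-{4-(benzyloxy)-3-[5,7-bis(benzyloxy)-2-(4-(benzyloxy)phenyl)-4-oxo-4H-chromen-6-yl]phenyl}-2,3-dihydro-4H-chromen-4-one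
Conditions: 26 (2 equiv), [RhCl(C2H4)2]2 (2.5 mol %), (1S,4S)-2,5-diphenylbicyclo[2.2.2]octa-2,5-diene (5.5 mol %), aq. KOH (0.3 equiv), toluene/H2O, 40 °C
Reagents that add atoms: none
Why: Hayashi–Miyaura reaction (rhodium-catalysed asymmetric 1,4-addition of arylboronic acids to chromones, known for 5,7-dioxygenated chromones), in which the aryl–rhodium species held by the C2-symmetric diene inserts the chromone C2=C3 bond from one face and so sets C2 as S, water releases the flavanone from the rhodium enolate, and the 2-aryl-substituted enone of the flavone in 22 is too hindered to compete.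

Step 17
Reactants: 27 the hexabenzyl ether of step 16
Product: 28 (2S)-2-{3-[5,7-dihydroxy-2-(4-hydroxyphenyl)-4-oxo-4H-chromen-6-yl]-4-hydroxyphenyl}-5,7-dihydroxy-2,3-dihydro-4H-chromen-4-one
Conditions: H2 (1 atm), 10% Pd/C, THF/MeOH, rt; filtration and base-free work-up
Reagents that add atoms: none
Why: Hydrogenolysis of six aryl benzyl ethers in neutral medium, where the flavone C2=C3 bond, the two donor-deactivated carbonyl groups and the benzylic C2–O bond react much more slowly and no base is present to open the flavanone and scramble C2.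

**Compound list**
1 | 2-hydroxyphenylacetic acid | OC(=O)Cc1ccccc1O | starting material
2 | (5-chloro-2-hydroxyphenyl)acetic acid | OC(=O)Cc1cc(Cl)ccc1O | intermediate
3 | benzyl [2-(benzyloxy)-5-chlorophenyl]acetate | O=C(Cc1cc(Cl)ccc1OCc1ccccc1)OCc1ccccc1 | intermediate
4 | [2-(benzyloxy)-5-chlorophenyl]acetic acid | OC(=O)Cc1cc(Cl)ccc1OCc1ccccc1 | intermediate
5 | [2-(benzyloxy)-5-chlorophenyl]acetyl chloride | O=C(Cl)Cc1cc(Cl)ccc1OCc1ccccc1 | intermediate
6 | 2,2,6-trimethyl-4H-1,3-dioxin-4-one | CC1=CC(=O)OC(C)(C)O1 | starting material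
7 | lithium 2,2-dimethyl-6-methylidene-6H-1,3-dioxin-4-olate | [Li+].C=C1C=C([O-])OC(C)(C)O1 | intermediate
8 | 6-{3-[2-(benzyloxy)-5-chlorophenyl]-2-oxopropyl}-2,2-dimethyl-4H-1,3-dioxin-4-one | CC1(C)OC(=O)C=C(CC(=O)Cc2cc(Cl)ccc2OCc2ccccc2)O1 | intermediate
9 | 6-[2-(benzyloxy)-5-chlorophenyl]hex-1-ene-1,3,5-trione (acylketene) | O=C=CC(=O)CC(=O)Cc1cc(Cl)ccc1OCc1ccccc1 | intermediate
10 | 6-{[2-(benzyloxy)-5-chlorophenyl]methyl}-4-hydroxy-2H-pyran-2-one | O=c1cc(O)cc(Cc2cc(Cl)ccc2OCc2ccccc2)o1 | intermediate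
11 | 4-(allyloxy)-6-{[2-(benzyloxy)-5-chlorophenyl]methyl}-2H-pyran-2-one | C=CCOc1cc(=O)oc(Cc2cc(Cl)ccc2OCc2ccccc2)c1 | intermediate
12 | allyl (2E)-3-(allyloxy)-6-[2-(benzyloxy)-5-chlorophenyl]-5-oxohex-2-enoate (present as its sodium enolate) | C=CCOC(=O)/C=C(OCC=C)\CC(=O)Cc1cc(Cl)ccc1OCc1ccccc1 | intermediate
13 | 5-(allyloxy)-2-[2-(benzyloxy)-5-chlorophenyl]benzene-1,3-diol | C=CCOc1cc(O)c(-c2cc(Cl)ccc2OCc2ccccc2)c(O)c1 | intermediate
14 | 5-(allyloxy)-1,3-bis(benzyloxy)-2-[2-(benzyloxy)-5-chlorophenyl]benzene | C=CCOc1cc(OCc2ccccc2)c(-c2cc(Cl)ccc2OCc2ccccc2)c(OCc2ccccc2)c1 | intermediate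
15 | 3,5-bis(benzyloxy)-4-[2-(benzyloxy)-5-chlorophenyl]phenol | Oc1cc(OCc2ccccc2)c(-c2cc(Cl)ccc2OCc2ccccc2)c(OCc2ccccc2)c1 | intermediate
16 | 3,5-bis(benzyloxy)-4-[2-(benzyloxy)-5-chlorophenyl]-2-iodophenol | Oc1cc(OCc2ccccc2)c(-c2cc(Cl)ccc2OCc2ccccc2)c(OCc2ccccc2)c1I | intermediate
17 | 1-(benzyloxy)-4-ethynylbenzene | C#Cc1ccc(OCc2ccccc2)cc1 | starting material
18 | 1-{2,4-bis(benzyloxy)-3-[2-(benzyloxy)-5-chlorophenyl]-6-hydroxyphenyl}-3-[4-(benzyloxy)phenyl]prop-2-yn-1-one | O=C(C#Cc1ccc(OCc2ccccc2)cc1)c1c(O)cc(OCc2ccccc2)c(-c2cc(Cl)ccc2OCc2ccccc2)c1OCc1ccccc1 | intermediate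
19 | (2E)-1-{2,4-bis(benzyloxy)-3-[2-(benzyloxy)-5-chlorophenyl]-6-hydroxyphenyl}-3-[4-(benzyloxy)phenyl]-3-(diethylamino)prop-2-en-1-one (drawn E; the push–pull alkene isomerises freely) | O=C(/C=C(/N(CC)CC)c1ccc(OCc2ccccc2)cc1)c1c(O)cc(OCc2ccccc2)c(-c2cc(Cl)ccc2OCc2ccccc2)c1OCc1ccccc1 | intermediate
20 | 5,7-bis(benzyloxy)-6-[2-(benzyloxy)-5-chlorophenyl]-2-[4-(benzyloxy)phenyl]-4H-chromen-4-one | O=c1cc(-c2ccc(OCc3ccccc3)cc2)oc2cc(OCc3ccccc3)c(-c3cc(Cl)ccc3OCc3ccccc3)c(OCc3ccccc3)c12 | intermediate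
21 | 5,7-bis(benzyloxy)-6-[2-(benzyloxy)-5-(4,4,5,5-tetramethyl-1,3,2-dioxaborolan-2-yl)phenyl]-2-[4-(benzyloxy)phenyl]-4H-chromen-4-one | O=c1cc(-c2ccc(OCc3ccccc3)cc2)oc2cc(OCc3ccccc3)c(-c3cc(B4OC(C)(C)C(C)(C)O4)ccc3OCc3ccccc3)c(OCc3ccccc3)c12 | intermediate
22 | {4-(benzyloxy)-3-[5,7-bis(benzyloxy)-2-(4-(benzyloxy)phenyl)-4-oxo-4H-chromen-6-yl]phenyl}boronic acid | O=c1cc(-c2ccc(OCc3ccccc3)cc2)oc2cc(OCc3ccccc3)c(-c3cc(B(O)O)ccc3OCc3ccccc3)c(OCc3ccccc3)c12 | intermediate
23 | 2,4,6-trihydroxyacetophenone | CC(=O)c1c(O)cc(O)cc1O | starting material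
24 | 1-[2,4-bis(benzyloxy)-6-hydroxyphenyl]ethan-1-one | CC(=O)c1c(O)cc(OCc2ccccc2)cc1OCc1ccccc1 | intermediate
25 | (2E)-1-[2,4-bis(benzyloxy)-6-hydroxyphenyl]-3-(dimethylamino)prop-2-en-1-one | CN(C)/C=C/C(=O)c1c(O)cc(OCc2ccccc2)cc1OCc1ccccc1 | intermediate
26 | 5,7-bis(benzyloxy)-4H-chromen-4-one | O=c1ccoc2cc(OCc3ccccc3)cc(OCc3ccccc3)c12 | intermediate
27 | (2S)-5,7-bis(benzyloxy)-2-{4-(benzyloxy)-3-[5,7-bis(benzyloxy)-2-(4-(benzyloxy)phenyl)-4-oxo-4H-chromen-6-yl]phenyl}-2,3-dihydro-4H-chromen-4-one | O=C1C[C@@H](c2ccc(OCc3ccccc3)c(-c3c(OCc4ccccc4)cc4oc(-c5ccc(OCc6ccccc6)cc5)cc(=O)c4c3OCc3ccccc3)c2)Oc2cc(OCc3ccccc3)cc(OCc3ccccc3)c21 | intermediate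
28 | (2S)-2-{3-[5,7-dihydroxy-2-(4-hydroxyphenyl)-4-oxo-4H-chromen-6-yl]-4-hydroxyphenyl}-5,7-dihydroxy-2,3-dihydro-4H-chromen-4-one (CNP0277421.1) | O=C1C[C@@H](c2ccc(O)c(-c3c(O)cc4oc(-c5ccc(O)cc5)cc(=O)c4c3O)c2)Oc2cc(O)cc(O)c21 | target

Total step count: 17.
Longest linear sequence: 15 (steps 1–13, 16 and 17).

**Steps most likely to fail**

**Step 7.**
- Risk: carbon acylation may stay slower than the reversible relactonisation at the temperatures the allyl enol ether tolerates. On longer heating the allyl group could then shift from oxygen to carbon by a [3,3] process, or alkoxide could cleave the ketone in a retro-Claisen sense.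
- Fallback, from 10 back to 15: the oxygen substituent is changed to one that has no sigmatropic pathway. The isomerisation can then be driven in the temperature range known for the 6-methyl series.
- Mitsunobu reaction of 10 with 4-methoxybenzyl alcohol gives 6-{[2-(benzyloxy)-5-chlorophenyl]methyl}-4-[(4-methoxybenzyl)oxy]-2H-pyran-2-one F1.
- Sodium 4-methoxybenzyl oxide (NaH, 4-methoxybenzyl alcohol, diglyme, 140–160 °C) takes it through the ring-opened 4-methoxybenzyl ester F2 to 2-[2-(benzyloxy)-5-chlorophenyl]-5-[(4-methoxybenzyl)oxy]benzene-1,3-diol F3.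
- BnBr and K2CO3 in DMF give 1,3-bis(benzyloxy)-2-[2-(benzyloxy)-5-chlorophenyl]-5-[(4-methoxybenzyl)oxy]benzene F4.
- CF3CO2H and Et3SiH in CH2Cl2 at 0 °C remove only the 4-methoxybenzyl group and give 15.

**Step 16.**
- Risk: protodeboronation of the electron-rich boronic acid may outrun insertion into the donor-substituted chromone. Facial selectivity may be insufficient, and base-induced ring opening may erode the configuration at C2.
- Fallback, from 20 and 24 back to 27: the flavanone ring is built from a chalcone and the enantiomers are separated.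
- Suzuki–Miyaura vinylation of 20 (K[CH2=CHBF3], Pd(OAc)2, RuPhos, K2CO3, THF/H2O, 80 °C) gives the styrene 5,7-bis(benzyloxy)-6-[2-(benzyloxy)-5-vinylphenyl]-2-[4-(benzyloxy)phenyl]-4H-chromen-4-one F5.
- Lemieux–Johnson cleavage (OsO4 cat., NaIO4, 2,6-lutidine, dioxane/H2O) attacks the terminal alkene in preference to the flavone enone and gives the benzaldehyde F6.
- Claisen–Schmidt condensation with 24 (KOH, EtOH/THF, rt) gives the 2'-hydroxychalcone F7.
- NaOAc in refluxing EtOH closes the ring by oxa-Michael addition to the racemic hexabenzyl flavanone F8.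
- Preparative chromatography on a chiral stationary phase delivers 27. The (2R)-enantiomer F9 is returned to F8 by base equilibration through F7.

**Step 11.**
- Risk: oxidative addition at the doubly ortho-substituted, electron-rich iodide may be sluggish.
- Risk: direct alkynylation without CO uptake, aminocarbonylation by diethylamine, or 5-exo closure of the ynone may divert material.
- Fallback, from 16 and 17 back to 18: the aryl ketone bond is made with an organolithium instead of by carbonylation.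
- MOMCl and i-Pr2NEt convert 16 into the methoxymethyl ether F10.
- Separately, n-BuLi converts 17 into the lithium acetylide F11, and N-methoxy-N-methylcarbamoyl chloride turns this into N-methoxy-N-methyl-3-[4-(benzyloxy)phenyl]prop-2-ynamide F12.
- Iodine–lithium exchange of F10 (n-BuLi, THF, −78 °C) gives the aryllithium F13, which adds to F12 to give the methoxymethyl-protected ynone F14.
- HCl in MeOH/THF frees the phenol to give 18. Diethylamine in warm THF then carries 18 through 19 to 20 as in the main route.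

**Further compounds**
F1 | step 7 | 6-{[2-(benzyloxy)-5-chlorophenyl]methyl}-4-[(4-methoxybenzyl)oxy]-2H-pyran-2-one | COc1ccc(COc2cc(=O)oc(Cc3cc(Cl)ccc3OCc3ccccc3)c2)cc1
F2 | step 7 | 4-methoxybenzyl (2E)-6-[2-(benzyloxy)-5-chlorophenyl]-3-[(4-methoxybenzyl)oxy]-5-oxohex-2-enoate | COc1ccc(COC(=O)/C=C(OCc2ccc(OC)cc2)\CC(=O)Cc2cc(Cl)ccc2OCc2ccccc2)cc1
F3 | step 7 | 2-[2-(benzyloxy)-5-chlorophenyl]-5-[(4-methoxybenzyl)oxy]benzene-1,3-diol | COc1ccc(COc2cc(O)c(-c3cc(Cl)ccc3OCc3ccccc3)c(O)c2)cc1
F4 | step 7 | 1,3-bis(benzyloxy)-2-[2-(benzyloxy)-5-chlorophenyl]-5-[(4-methoxybenzyl)oxy]benzene | COc1ccc(COc2cc(OCc3ccccc3)c(-c3cc(Cl)ccc3OCc3ccccc3)c(OCc3ccccc3)c2)cc1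
F5 | step 16 | 5,7-bis(benzyloxy)-6-[2-(benzyloxy)-5-vinylphenyl]-2-[4-(benzyloxy)phenyl]-4H-chromen-4-one | O=c1cc(-c2ccc(OCc3ccccc3)cc2)oc2cc(OCc3ccccc3)c(-c3cc(C=C)ccc3OCc3ccccc3)c(OCc3ccccc3)c12
F6 | step 16 | 4-(benzyloxy)-3-[5,7-bis(benzyloxy)-2-(4-(benzyloxy)phenyl)-4-oxo-4H-chromen-6-yl]benzaldehyde | O=Cc1ccc(OCc2ccccc2)c(-c2c(OCc3ccccc3)cc3oc(-c4ccc(OCc5ccccc5)cc4)cc(=O)c3c2OCc2ccccc2)c1
F7 | step 16 | (2E)-1-[2,4-bis(benzyloxy)-6-hydroxyphenyl]-3-{4-(benzyloxy)-3-[5,7-bis(benzyloxy)-2-(4-(benzyloxy)phenyl)-4-oxo-4H-chromen-6-yl]phenyl}prop-2-en-1-one | O=C(/C=C/c1ccc(OCc2ccccc2)c(-c2c(OCc3ccccc3)cc3oc(-c4ccc(OCc5ccccc5)cc4)cc(=O)c3c2OCc2ccccc2)c1)c1c(O)cc(OCc2ccccc2)cc1OCc1ccccc1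
F8 | step 16 | racemic hexabenzyl flavanone (racemate of 27) | O=C1CC(c2ccc(OCc3ccccc3)c(-c3c(OCc4ccccc4)cc4oc(-c5ccc(OCc6ccccc6)cc5)cc(=O)c4c3OCc3ccccc3)c2)Oc2cc(OCc3ccccc3)cc(OCc3ccccc3)c21
F9 | step 16 | (2R)-enantiomer of 27 | O=C1C[C@H](c2ccc(OCc3ccccc3)c(-c3c(OCc4ccccc4)cc4oc(-c5ccc(OCc6ccccc6)cc5)cc(=O)c4c3OCc3ccccc3)c2)Oc2cc(OCc3ccccc3)cc(OCc3ccccc3)c21
F10 | step 11 | 1,5-bis(benzyloxy)-2-[2-(benzyloxy)-5-chlorophenyl]-4-iodo-3'-free ring methoxymethyl ether: 3,5-bis(benzyloxy)-4-[2-(benzyloxy)-5-chlorophenyl]-2-iodo-1-(methoxymethoxy)benzene | COCOc1cc(OCc2ccccc2)c(-c2cc(Cl)ccc2OCc2ccccc2)c(OCc2ccccc2)c1I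
F11 | step 11 | lithium [4-(benzyloxy)phenyl]acetylide | [Li]C#Cc1ccc(OCc2ccccc2)cc1
F12 | step 11 | N-methoxy-N-methyl-3-[4-(benzyloxy)phenyl]prop-2-ynamide | CON(C)C(=O)C#Cc1ccc(OCc2ccccc2)cc1
F13 | step 11 | {2,4-bis(benzyloxy)-3-[2-(benzyloxy)-5-chlorophenyl]-6-(methoxymethoxy)phenyl}lithium | [Li]c1c(OCOC)cc(OCc2ccccc2)c(-c2cc(Cl)ccc2OCc2ccccc2)c1OCc1ccccc1
F14 | step 11 | 1-{2,4-bis(benzyloxy)-3-[2-(benzyloxy)-5-chlorophenyl]-6-(methoxymethoxy)phenyl}-3-[4-(benzyloxy)phenyl]prop-2-yn-1-one | COCOc1cc(OCc2ccccc2)c(-c2cc(Cl)ccc2OCc2ccccc2)c(OCc2ccccc2)c1C(=O)C#Cc1ccc(OCc2ccccc2)cc1
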